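**Retrosynthetic overview** (eudesmane numbering: C4 = carbinol carbon with methyl C15, C5 = fusion CH, C6 = ester carbon, C7 = isopropyl carbon, C10 = quaternary fusion carbon with methyl C14)

1. The C6–O ester bond to isoferulic acid (phenol as TBS ether) is cut last; the 4β-carbinol goes back to a 4(15)-alkene (epoxidation steered by the axial 6β-hydroxyl, then hydride opening) and the 6β-hydroxyl to a 6α-acetate (oxidation, then reduction).
2. Key disconnection: the C5–C10 bond shared by rings A and B, the fusion bond whose 10β-methyl is trans to H-5α. Cutting it opens the trans-decalin to a ten-membered (E,E)-germacra-1(10),4-diene ring in which C1=C10 lies across from C4=C5, so one acid-induced transannular closure makes rings A and B together.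
3. The ten-membered ring is made first, by closing C6–C7 in a CrCl2-mediated allylation of 12-bromofarnesal (five steps from (2E,6E)-farnesol). The racemic alcohol is resolved in the same operation that acetylates it, and the isopropenyl group is hydrogenated before the key step, so that only the two ring alkenes meet the acid and only one alkene meets the later directed epoxidation.
4. Ring order: ten-membered carbocycle (step 6), then rings A and B at once (step 9).

Key step: step 9

Assumption: in step 7 the lipase is taken to follow Kazlauskas' rule with the branched C7 side of the carbinol as the large group, so that it acetylates the (6R,7S)-alcohol; should it prefer the antipode, the wanted enantiomer is the alcohol left over and Ac2O/pyridine gives the same acetate.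

**Route**

Step 1
Reactants: 1 (2E,6E)-farnesol
Product: 2 (2E,6E)-farnesyl tert-butyldimethylsilyl (TBS) ether
Conditions: TBSCl, imidazole, DMF, 0 °C to rt
Reagents that add atoms: tert-butyldimethylsilyl chloride, CC(C)(C)[Si](C)(C)Cl
Why: Imidazole-promoted silylation of the primary allylic alcohol masks C1–OH and, through the inductive pull of the allylic oxygen, leaves the 2,3-alkene the least reactive one in the allylic oxidation that follows; no stereocentre is involved.

Step 2
Reactants: 2 (2E,6E)-farnesyl TBS ether
Product: 3 (2E,6E,10E)-12-hydroxyfarnesyl TBS ether (TBSO at C1, HO at C12)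
Conditions: SeO2 (cat.), t-BuOOH, salicylic acid (cat.), CH2Cl2, 0 °C to rt
Reagents that add atoms: tert-butyl hydroperoxide, CC(C)(C)OO (its oxygen is passed on through catalytic SeO2, O=[Se]=O)
Why: Sharpless allylic oxidation (ene reaction, then [2,3]-shift) attacks the most electron-rich, terminal trisubstituted alkene and there the methyl group trans to the chain, so the new CH2OH keeps the 10E geometry.

Step 3
Reactants: 3 (2E,6E,10E)-12-hydroxyfarnesyl TBS ether
Product: 4 (2E,6E,10E)-12-bromofarnesyl TBS ether
Conditions: CBr4, PPh3, CH2Cl2, 0 °C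
Reagents that add atoms: carbon tetrabromide, BrC(Br)(Br)Br
Why: Appel bromination replaces the primary allylic hydroxyl by SN2 displacement of the oxyphosphonium group at C12, so the 10E-alkene is not shifted and the silyl ether is untouched.

Step 4
Reactants: 4 (2E,6E,10E)-12-bromofarnesyl TBS ether
Product: 5 (2E,6E,10E)-12-bromofarnesol
Conditions: 48% aq. HF, MeCN, 0 °C
Reagents that add atoms: none
Why: Acidic fluoride desilylation removes the primary TBS ether within minutes under non-basic, weakly nucleophilic conditions, under which the allylic bromide is not displaced as it could be by Bu4NF or an alkoxide.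

Step 5
Reactants: 5 (2E,6E,10E)-12-bromofarnesol
Product: 6 (2E,6E,10E)-12-bromofarnesal
Conditions: MnO2 (activated), CH2Cl2, rt
Reagents that add atoms: none
Why: MnO2 oxidation is selective for the allylic alcohol, stops at the (2E)-enal and leaves the allylic bromide alone.

Step 6
Reactants: 6 (2E,6E,10E)-12-bromofarnesal
Product: 7 rac-(1(10)E,4E,6R*,7S*)-germacra-1(10),4,11-trien-6-ol (OH and isopropenyl trans on the ring; racemate)
Conditions: CrCl2 (6 equiv), THF, rt, slow addition of 6 (final 0.005 M); pH 7 work-up, Et3N-washed silica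
Reagents that add atoms: none
Why: Intramolecular Nozaki–Hiyama allylation: divalent chromium turns the allylic bromide into an allylchromium species that adds through its γ-carbon (C7) to the enal carbonyl (C6) in a chair-like transition state, which closes the ten-membered ring with both E-alkenes intact and should place OH and isopropenyl trans (6R*,7S*), as in related closures of germacrane rings; with no chiral element present the product is racemic.

Step 7
Reactants: 7 rac-(1(10)E,4E,6R*,7S*)-germacra-1(10),4,11-trien-6-ol
Product: 8 (1(10)E,4E,6R,7S)-germacra-1(10),4,11-trien-6-yl acetate (6α-OAc, 7β-isopropenyl)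
Conditions: lipase PS (Burkholderia cepacia, immobilised), vinyl acetate, t-BuOMe, 30 °C, stopped short of half conversion
Reagents that add atoms: vinyl acetate, CC(=O)OC=C
Why: Lipase-catalysed kinetic resolution by irreversible transesterification should acetylate the (6R,7S)-half of 7 (Kazlauskas' rule, C7 side as the large group) and leave the (6S,7R)-half as the alcohol, to be removed by chromatography, so that the absolute configuration at C6 and C7 and the acetate needed for the key step are secured in one operation.

Step 8
Reactants: 8 (1(10)E,4E,6R,7S)-germacra-1(10),4,11-trien-6-yl acetate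
Product: 9 (1(10)E,4E,6S,7S)-germacra-1(10),4-dien-6-yl acetate (6α-OAc, 7β-isopropyl; same spatial arrangement as 8, the C6 descriptor changes only by priority)
Conditions: H2 (1 atm), RhCl(PPh3)3 (5 mol%), benzene, rt
Reagents that add atoms: none
Why: Homogeneous hydrogenation with RhCl(PPh3)3 discriminates by alkene substitution, so the 1,1-disubstituted isopropenyl group should be reduced while the two trisubstituted ring alkenes and the allylic acetate remain; no stereocentre is formed or touched, and room temperature avoids Cope rearrangement of the (E,E)-cyclodecadiene.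

Step 9
Reactants: 9 (1(10)E,4E,6S,7S)-germacra-1(10),4-dien-6-yl acetate
Product: 10 (5S,6S,7S,10R)-eudesm-4(15)-en-6-yl acetate (6α-OAc, H-5α, 10β-CH3, 7β-isopropyl)
Conditions: TsOH·H2O (0.1 equiv), CH2Cl2, 0 °C
Reagents that add atoms: none
Why: Acid protonates C1 of the 1(10)-alkene and the developing C10 cation is taken up across the ring by C5 of the C4=C5 alkene (new C5–C10 bond), after which the tertiary C4 cation loses a C15 proton to leave the 4(15)-alkene. The closest known reaction type is the acid-induced transannular cation–olefin cyclization of (E,E)-germacra-1(10),4-dienes such as costunolide and hedycaryol to eudesmanes. Ring A closes in a 6-endo-trig mode (C4 and C5 both end up in ring A) and ring B in a 6-exo-trig mode (C4 lies outside ring B), both through the same bond. C10 and C5 are set by the crown (chair–chair) conformer of the ten-membered ring, in which both ring methyls point to the β-face and the C6 acetoxy and C7 isopropyl groups sit pseudo-equatorial, so the inner faces of the two alkenes join to give the 10β-methyl and H-5α (trans-decalin, 5S,10R) while C6 and C7 are untouched. The step needs protonation at C1 rather than C5 and no ionization of the allylic acetate: the acetoxy group lowers the basicity of the 4,5-alkene inductively, participation of that alkene lets ring closure outrun acetate loss, and the isopropenyl group that would compete for the proton was saturated in step 8. A Δ3 isomer from loss of a C3 proton can be carried along, because the directed β-epoxidation and diaxial hydride opening later give the same 4β-alcohol.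

Step 10
Reactants: 10 (5S,6S,7S,10R)-eudesm-4(15)-en-6-yl acetate
Product: 11 (5S,6S,7S,10R)-eudesm-4(15)-en-6-ol (6α-OH, equatorial)
Conditions: K2CO3, MeOH, 40 °C
Reagents that add atoms: none
Why: Base-catalysed transesterification with methanol removes the acetate without touching the exocyclic alkene or any stereocentre.

Step 11
Reactants: 11 (5S,6S,7S,10R)-eudesm-4(15)-en-6-ol
Product: 12 (5S,7S,10R)-eudesm-4(15)-en-6-one
Conditions: Dess–Martin periodinane, NaHCO3, CH2Cl2, 0 °C; crude ketone used at once
Reagents that add atoms: none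
Why: Dess–Martin oxidation under buffered, near-neutral conditions should give the β,γ-unsaturated ketone without enolisation, so that the 4(15)-alkene does not move into conjugation and C5 and C7 keep their configuration.

Step 12
Reactants: 12 (5S,7S,10R)-eudesm-4(15)-en-6-one
Product: 13 (5S,6R,7S,10R)-eudesm-4(15)-en-6-ol (6β-OH, axial)
Conditions: LiAlH4, Et2O, −78 °C
Reagents that add atoms: none
Why: Hydride reduction of the ketone: the β-face of C6 is shielded by the syn-axial 10β-methyl, as in 6-oxo steroids, so hydride should arrive from the α-face and set the axial 6β-alcohol (6R), and the fast low-temperature reduction outruns enolisation.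

Step 13
Reactants: 13 (5S,6R,7S,10R)-eudesm-4(15)-en-6-ol
Product: 14 (4S,5S,6R,7S,10R)-4,15-epoxyeudesman-6-ol (epoxide oxygen β on C4, 6β-OH)
Conditions: VO(acac)2 (5 mol%), t-BuOOH (decane), CH2Cl2, 0 °C to rt
Reagents that add atoms: tert-butyl hydroperoxide, CC(C)(C)OO
Why: Vanadium-catalysed hydroxyl-directed epoxidation of a homoallylic alcohol: the axial 6β-alkoxide binds the vanadium peroxide and delivers oxygen to the β-face of the only alkene left, C4=C15, which sets C4 with its oxygen β.

Step 14
Reactants: 14 (4S,5S,6R,7S,10R)-4,15-epoxyeudesman-6-ol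
Product: 15 (4S,5S,6R,7S,10R)-eudesmane-4,6-diol (4β-OH, 4α-CH3, 6β-OH)
Conditions: LiAlH4, THF, 0 °C to reflux
Reagents that add atoms: none
Why: Hydride opens the 2,2-disubstituted oxirane by SN2 attack at its primary carbon C15, so the C4–O bond and with it the 4β-configuration are kept and C15 becomes the 4α-methyl group.

Step 15
Reactants: 16 isoferulic acid
Product: 18 (E)-3-[3-(tert-butyldimethylsilyloxy)-4-methoxyphenyl]acrylic acid, via silyl ester 17 (not isolated)
Conditions: TBSCl (2.5 equiv), imidazole, DMF, rt; then AcOH/THF/H2O, rt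
Reagents that add atoms: tert-butyldimethylsilyl chloride, CC(C)(C)[Si](C)(C)Cl
Why: Silylation of both the phenol and the acid followed by selective hydrolysis of the much more labile silyl ester leaves the aryl TBS ether and the E-alkene untouched.

Step 16
Reactants: 18 (E)-3-[3-(tert-butyldimethylsilyloxy)-4-methoxyphenyl]acrylic acid
Product: 19 (E)-3-[3-(tert-butyldimethylsilyloxy)-4-methoxyphenyl]acryloyl chloride
Conditions: (COCl)2, DMF (cat.), CH2Cl2, 0 °C to rt; evaporate, use crude
Reagents that add atoms: oxalyl chloride, O=C(Cl)C(=O)Cl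
Why: Acid chloride formation through the Vilsmeier-type chloroiminium intermediate is standard for silyl-protected hydroxycinnamic acids, and the cinnamoyl chloride cannot form a ketene.

Step 17
Reactants: 15 (4S,5S,6R,7S,10R)-eudesmane-4,6-diol; 19 (E)-3-[3-(tert-butyldimethylsilyloxy)-4-methoxyphenyl]acryloyl chloride
Product: 20 (4S,5S,6R,7S,10R)-4-hydroxyeudesman-6-yl (E)-3-[3-(tert-butyldimethylsilyloxy)-4-methoxyphenyl]acrylate
Conditions: DMAP, Et3N, toluene, 80 °C
Reagents that add atoms: none
Why: DMAP-catalysed acylation (nucleophilic catalysis through the acylpyridinium ion) should esterify the hindered secondary 6β-hydroxyl while the tertiary 4β-hydroxyl does not react, with retention at C6 because the C6–O bond is not broken.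

Step 18
Reactants: 20 (4S,5S,6R,7S,10R)-4-hydroxyeudesman-6-yl (E)-3-[3-(tert-butyldimethylsilyloxy)-4-methoxyphenyl]acrylate
Product: 21 (4S,5S,6R,7S,10R)-4-hydroxyeudesman-6-yl (E)-3-(3-hydroxy-4-methoxyphenyl)acrylate (CNP0291757.1)
Conditions: Bu4NF, AcOH, THF, 0 °C
Reagents that add atoms: none
Why: Fluoride desilylation of the aryl silyl ether, buffered with acetic acid so that the phenoxide is protonated at once, frees the phenol without cleaving or shifting the cinnamate ester.

**Compound list**

1 | (2E,6E)-farnesol | CC(C)=CCC/C(C)=C/CC/C(C)=C/CO | starting material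
2 | (2E,6E)-farnesyl TBS ether | CC(C)=CCC/C(C)=C/CC/C(C)=C/CO[Si](C)(C)C(C)(C)C | intermediate
3 | (2E,6E,10E)-12-hydroxyfarnesyl TBS ether | OC/C(C)=C/CC/C(C)=C/CC/C(C)=C/CO[Si](C)(C)C(C)(C)C | intermediate
4 | (2E,6E,10E)-12-bromofarnesyl TBS ether | BrC/C(C)=C/CC/C(C)=C/CC/C(C)=C/CO[Si](C)(C)C(C)(C)C | intermediate
5 | (2E,6E,10E)-12-bromofarnesol | BrC/C(C)=C/CC/C(C)=C/CC/C(C)=C/CO | intermediate
6 | (2E,6E,10E)-12-bromofarnesal | BrC/C(C)=C/CC/C(C)=C/CC/C(C)=C/C=O | intermediate
7 | rac-(1(10)E,4E,6R*,7S*)-germacra-1(10),4,11-trien-6-ol (racemate; SMILES shows the 6R,7S half) | O[C@@H]1/C=C(\C)CC/C=C(\C)CC[C@H]1C(C)=C | intermediate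
8 | (1(10)E,4E,6R,7S)-germacra-1(10),4,11-trien-6-yl acetate | CC(=O)O[C@@H]1/C=C(\C)CC/C=C(\C)CC[C@H]1C(C)=C | intermediate
9 | (1(10)E,4E,6S,7S)-germacra-1(10),4-dien-6-yl acetate | CC(=O)O[C@@H]1/C=C(\C)CC/C=C(\C)CC[C@H]1C(C)C | intermediate
10 | (5S,6S,7S,10R)-eudesm-4(15)-en-6-yl acetate | CC(=O)O[C@@H]1[C@@H]2[C@](C)(CCCC2=C)CC[C@H]1C(C)C | intermediate
11 | (5S,6S,7S,10R)-eudesm-4(15)-en-6-ol (6α-OH) | O[C@@H]1[C@@H]2[C@](C)(CCCC2=C)CC[C@H]1C(C)C | intermediate
12 | (5S,7S,10R)-eudesm-4(15)-en-6-one | O=C1[C@@H]2[C@](C)(CCCC2=C)CC[C@H]1C(C)C | intermediate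
13 | (5S,6R,7S,10R)-eudesm-4(15)-en-6-ol (6β-OH) | O[C@H]1[C@@H]2[C@](C)(CCCC2=C)CC[C@H]1C(C)C | intermediate
14 | (4S,5S,6R,7S,10R)-4,15-epoxyeudesman-6-ol (4β,15-epoxide) | O[C@H]1[C@@H]2[C@](C)(CCC[C@]23OC3)CC[C@H]1C(C)C | intermediate
15 | (4S,5S,6R,7S,10R)-eudesmane-4,6-diol (4β,6β) | O[C@H]1[C@@H]2[C@](C)(CCC[C@]2(C)O)CC[C@H]1C(C)C | intermediate
16 | isoferulic acid, (E)-3-(3-hydroxy-4-methoxyphenyl)acrylic acid | COc1ccc(/C=C/C(=O)O)cc1O | starting material
17 | tert-butyldimethylsilyl (E)-3-[3-(tert-butyldimethylsilyloxy)-4-methoxyphenyl]acrylate | COc1ccc(/C=C/C(=O)O[Si](C)(C)C(C)(C)C)cc1O[Si](C)(C)C(C)(C)C | intermediate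
18 | (E)-3-[3-(tert-butyldimethylsilyloxy)-4-methoxyphenyl]acrylic acid | COc1ccc(/C=C/C(=O)O)cc1O[Si](C)(C)C(C)(C)C | intermediate
19 | (E)-3-[3-(tert-butyldimethylsilyloxy)-4-methoxyphenyl]acryloyl chloride | COc1ccc(/C=C/C(=O)Cl)cc1O[Si](C)(C)C(C)(C)C | intermediate
20 | (4S,5S,6R,7S,10R)-4-hydroxyeudesman-6-yl (E)-3-[3-(tert-butyldimethylsilyloxy)-4-methoxyphenyl]acrylate | COc1ccc(/C=C/C(=O)O[C@H]2[C@@H]3[C@](C)(CCC[C@]3(C)O)CC[C@H]2C(C)C)cc1O[Si](C)(C)C(C)(C)C | intermediate
21 | (4S,5S,6R,7S,10R)-4-hydroxyeudesman-6-yl (E)-3-(3-hydroxy-4-methoxyphenyl)acrylate, CNP0291757.1 | COc1ccc(/C=C/C(=O)O[C@H]2[C@@H]3[C@](C)(CCC[C@]3(C)O)CC[C@H]2C(C)C)cc1O | target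

**Step count**

Total steps: 18. Longest linear sequence: 16 (steps 1 to 14, 17 and 18); steps 15 and 16 prepare the acyl partner.

**Steps most likely to fail**

Step 9 (key step). The C4 cation may lose a proton toward C5 instead of C15 or C3, or the allylic acetate may ionize before the ring closes. The fallback sets out from 9 and ends the same transannular closure with water instead of proton loss (HClO4, acetone/H2O, 0 °C). Anti addition across C4=C5 places the new hydroxyl equatorial and should give 6α-acetoxy-5α-eudesman-4α-ol F1. SOCl2/pyridine at 0 °C then eliminates the equatorial chlorosulfite, which has antiperiplanar hydrogens only on the axial C15 methyl group, and this should give the exocyclic alkene 10, where the route is rejoined.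

Step 7. The enzyme may fail to tell the two enantiomers apart, or may acylate the hindered ring carbinol too slowly. The fallback sets out from 7 and resolves it through covalent diastereomers. Esterification with (S)-O-methylmandelic acid (DCC, cat. DMAP, CH2Cl2, 0 °C) gives (6R,7S)-germacra-1(10),4,11-trien-6-yl (S)-O-methylmandelate F2 and (6S,7R)-germacra-1(10),4,11-trien-6-yl (S)-O-methylmandelate F3, which are separated by chromatography. K2CO3/MeOH frees (1(10)E,4E,6R,7S)-germacra-1(10),4,11-trien-6-ol F4 from F2, and Ac2O/pyridine/DMAP converts it into 8, where the route is rejoined.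

Step 11. While the ketone is made and handled, the 4(15)-alkene may move into conjugation or C5 may epimerise through the enol; the reduction in step 12 depends on the ketone arriving intact. The fallback sets out from 11 and removes the alkene before C6 is oxidised. Ozonolysis (O3, CH2Cl2/MeOH, −78 °C; Me2S) gives 6α-hydroxy-15-nor-5α-eudesman-4-one F5. MeMgBr/CeCl3 (THF, −78 °C) should add to C4 from the α-face, away from the 10β-methyl, to give 5α-eudesmane-4β,6α-diol F6. Dess–Martin oxidation of the secondary hydroxyl gives 4β-hydroxy-5α-eudesman-6-one F7, which has no alkene to migrate, and LiAlH4 at −78 °C reduces it from the α-face as in step 12 to the diol 15, where the route is rejoined.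

**Further compounds**

F1 | step 9 | 6α-acetoxy-5α-eudesman-4α-ol | CC(=O)O[C@@H]1[C@@H]2[C@](C)(CCC[C@@]2(C)O)CC[C@H]1C(C)C
F2 | step 7 | (6R,7S)-germacra-1(10),4,11-trien-6-yl (S)-O-methylmandelate | CO[C@H](C(=O)O[C@@H]1/C=C(\C)CC/C=C(\C)CC[C@H]1C(C)=C)c1ccccc1
F3 | step 7 | (6S,7R)-germacra-1(10),4,11-trien-6-yl (S)-O-methylmandelate | CO[C@H](C(=O)O[C@H]1/C=C(\C)CC/C=C(\C)CC[C@@H]1C(C)=C)c1ccccc1
F4 | step 7 | (1(10)E,4E,6R,7S)-germacra-1(10),4,11-trien-6-ol, single enantiomer | O[C@@H]1/C=C(\C)CC/C=C(\C)CC[C@H]1C(C)=C
F5 | step 11 | 6α-hydroxy-15-nor-5α-eudesman-4-one | O[C@@H]1[C@@H]2[C@](C)(CCCC2=O)CC[C@H]1C(C)C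
F6 | step 11 | 5α-eudesmane-4β,6α-diol | O[C@@H]1[C@@H]2[C@](C)(CCC[C@]2(C)O)CC[C@H]1C(C)C
F7 | step 11 | 4β-hydroxy-5α-eudesman-6-one | O=C1[C@@H]2[C@](C)(CCC[C@]2(C)O)CC[C@H]1C(C)C
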